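**Retrosynthetic overview**
- The target is opened at C8–CH2: (2S)-6-(2-hydroxybenzyl)pinocembrin plus the o-quinone methide (a hetero-diene) of a "dimeric" salicyl alcohol. The diene is captured by the enolic edge of ring A (formal oxa-[4+2], then rearomatising ring-opening).
- The 6-benzyl flavanone is opened at C6–CH2 in the same way: (2S)-pinocembrin, bought with the only stereocentre, plus the o-quinone methide of salicyl alcohol.
- The dimeric salicyl alcohol comes from hydride reduction/deacetylation of a diarylmethane aldehyde, itself made by sp3–sp2 Suzuki coupling of two catalogue arenes.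
- No ring of the skeleton is built: rings A, B, C and all phenol rings are bought. Only transient o-quinone methides and three C–C bonds are made, in the order diarylmethane, C6–CH2, C8–CH2.

Assumption: commercial (2S)-(−)-pinocembrin of natural origin is taken as enantiopure, and compounds 1 and 2 are taken as catalogue items.

**Step 1**
Reactants: 1 2-(chloromethyl)phenyl acetate; 2 2-hydroxy-5-(4,4,5,5-tetramethyl-1,3,2-dioxaborolan-2-yl)benzaldehyde
Product: 3 2-[(3-formyl-4-hydroxyphenyl)methyl]phenyl acetate
Conditions: Pd(OAc)2 (2 mol%), SPhos (4 mol%), K3PO4·H2O (2.5 equiv), toluene, 60 °C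
Reagents that add atoms: none
Why: Suzuki–Miyaura sp3–sp2 coupling (zerovalent palladium inserts into the benzylic C–Cl bond, the phosphate-activated aryl boronate transmetalates, reductive elimination follows); the acetate stops the benzylic chloride collapsing to an o-quinone methide, and the substitution pattern of both rings is fixed by the building blocks.

**Step 2**
Reactants: 3 2-[(3-formyl-4-hydroxyphenyl)methyl]phenyl acetate
Product: 4 4-[(2-hydroxyphenyl)methyl]-2-(hydroxymethyl)phenol
Conditions: LiAlH4 (2 equiv), THF, 0 °C to rt; aq. NH4Cl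
Reagents that add atoms: none
Why: Hydride reduction: LiAlH4 reduces the aldehyde to the benzylic alcohol and cleaves the aryl acetate (to ethanol) in one operation, and at 0 °C to rt the salicyl CH2OH is not reduced further.

**Step 3**
Reactants: 5 (2S)-5,7-dihydroxy-2-phenylchroman-4-one [(2S)-pinocembrin]; 6 2-(hydroxymethyl)phenol (salicyl alcohol)
Product: 8 (2S)-5,7-dihydroxy-6-(2-hydroxybenzyl)-2-phenylchroman-4-one (isochamanetin), via o-quinone methide 7 (not isolated)
Conditions: ZnCl2 (2 equiv), dry 1,4-dioxane, 85 °C; 6 (1 equiv) added over 3 h to 5 (2 equiv); silica chromatography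
Reagents that add atoms: none
Why: ZnCl2 dehydrates zinc-bound 6 to the o-quinone methide 7, a hetero-diene captured by the enolic C5(OH)=C6 edge of ring A in a formal oxa-[4+2] addition with immediate rearomatising ring-opening (a Friedel–Crafts-type ortho-hydroxybenzylation); C6 is expected to be the more nucleophilic carbon of a neutral 5,7-dihydroxyflavanone (the C8 isomer and the 6,8-bis-adduct are removed on silica), and the non-basic medium leaves the bought C2 (S) centre untouched.

**Step 4**
Reactants: 8 (2S)-5,7-dihydroxy-6-(2-hydroxybenzyl)-2-phenylchroman-4-one; 4 4-[(2-hydroxyphenyl)methyl]-2-(hydroxymethyl)phenol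
Product: 10 isouvarinol [(2S)-5,7-dihydroxy-6-(2-hydroxybenzyl)-8-[2-hydroxy-5-(2-hydroxybenzyl)benzyl]-2-phenylchroman-4-one], via benzylated o-quinone methide 9 (not isolated)
Conditions: ZnCl2 (2 equiv), dry 1,4-dioxane, 85 °C; 4 (1.5 equiv) added in portions
Reagents that add atoms: none
Why: The same ZnCl2-mediated o-quinone methide generation and capture (formal oxa-[4+2], then rearomatisation; Friedel–Crafts-type C-benzylation) now finds only C8 free on the phloroglucinol ring, which is far more nucleophilic than the simple phenol rings of 8, 4 or 9, so 9 is delivered there and C2 (S) is carried through unchanged.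

**Compound list**
1 | 2-(chloromethyl)phenyl acetate | CC(=O)Oc1ccccc1CCl | starting material
2 | 2-hydroxy-5-(4,4,5,5-tetramethyl-1,3,2-dioxaborolan-2-yl)benzaldehyde | O=Cc1cc(B2OC(C)(C)C(C)(C)O2)ccc1O | starting material
3 | 2-[(3-formyl-4-hydroxyphenyl)methyl]phenyl acetate | CC(=O)Oc1ccccc1Cc1ccc(O)c(C=O)c1 | intermediate
4 | 4-[(2-hydroxyphenyl)methyl]-2-(hydroxymethyl)phenol | OCc1cc(Cc2ccccc2O)ccc1O | intermediate
5 | (2S)-5,7-dihydroxy-2-phenylchroman-4-one, (2S)-pinocembrin | O=C1C[C@@H](c2ccccc2)Oc2cc(O)cc(O)c21 | starting material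
6 | 2-(hydroxymethyl)phenol, salicyl alcohol | OCc1ccccc1O | starting material
7 | 6-methylidenecyclohexa-2,4-dien-1-one, o-quinone methide of 6 (not isolated) | C=C1C=CC=CC1=O | intermediate
8 | (2S)-5,7-dihydroxy-6-(2-hydroxybenzyl)-2-phenylchroman-4-one, isochamanetin | O=C1C[C@@H](c2ccccc2)Oc2cc(O)c(Cc3ccccc3O)c(O)c21 | intermediate
9 | 4-(2-hydroxybenzyl)-6-methylidenecyclohexa-2,4-dien-1-one, o-quinone methide of 4 (not isolated) | C=C1C=C(Cc2ccccc2O)C=CC1=O | intermediate
10 | isouvarinol, (2S)-5,7-dihydroxy-6-(2-hydroxybenzyl)-8-[2-hydroxy-5-(2-hydroxybenzyl)benzyl]-2-phenylchroman-4-one | O=C1C[C@@H](c2ccccc2)Oc2c(Cc3cc(Cc4ccccc4O)ccc3O)c(O)c(Cc3ccccc3O)c(O)c21 | target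

**Totals**
Total step count: 4. Longest linear sequence: 3 steps (steps 1, 2 and 4); the other branch is steps 3 and 4.

**Steps most likely to fail, with fallbacks**

Step 3. The mono-benzylation may give a poor 6:8 ratio, too much bis-adduct, or some loss of ee if acid opens the flavanone to the chalcone (check by chiral HPLC). The fallback uses a blocking group and reverses the order of the two benzylations. It sets out from 5 and comes back to the route at 10.
- N-Iodosuccinimide in DMF at rt (neutral; C6-selective on 5,7-dihydroxyflavonoids) gives (2S)-5,7-dihydroxy-6-iodo-2-phenylchroman-4-one F1.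
- F1 is coupled with 4 at the only free ring A carbon, C8 (ZnCl2, dioxane, 60 °C), to give (2S)-5,7-dihydroxy-8-[2-hydroxy-5-(2-hydroxybenzyl)benzyl]-6-iodo-2-phenylchroman-4-one F2.
- Hydrodeiodination (Pd(OAc)2, PPh3, HCO2Na, DMF, 50 °C) gives (2S)-5,7-dihydroxy-8-[2-hydroxy-5-(2-hydroxybenzyl)benzyl]-2-phenylchroman-4-one F3.
- F3 is hydroxybenzylated at its now unique C6 with 6 (ZnCl2, dioxane, 85 °C) to give 10.

Step 4. C8 is hindered, 4 can self-condense under the Lewis acid before it is captured, and long heating with ZnCl2 risks racemisation. The fallback changes the electrophile to a masked, Lewis-acid-free o-quinone methide source. It sets out from 4 and comes back at 10.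
- 4 is condensed with PhB(OH)2 (toluene, Dean–Stark) to the cyclic boronate 2-[(2-phenyl-4H-1,3,2-benzodioxaborin-6-yl)methyl]phenol F4, which has no free salicyl alcohol and can be purified and stored.
- F4 is heated with 8 (mesitylene, about 150 °C, sealed tube). It releases 9 by retro-hetero-Diels–Alder loss of the phenylboron unit, and capture at C8 gives 10.

Step 1. The aryl acetate may be lost before coupling (giving an o-quinone methide from the free 2-hydroxybenzyl chloride), or the phenoxide of 2 may be O-benzylated. The fallback swaps the base-labile ester for a robust ether with a separate deprotection, so standard aqueous Suzuki conditions can be used. It sets out from 2 and comes back at 4.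
- 2 is coupled with 2-methoxybenzyl chloride (Pd(PPh3)4, K2CO3, dioxane/H2O, 80 °C) to give 2-hydroxy-5-(2-methoxybenzyl)benzaldehyde F5.
- BBr3 (CH2Cl2, −78 to 0 °C) gives 2-hydroxy-5-(2-hydroxybenzyl)benzaldehyde F6.
- NaBH4 (MeOH, 0 °C) reduces F6 to 4.

**Further compounds**
F1 | step 3 | (2S)-5,7-dihydroxy-6-iodo-2-phenylchroman-4-one | O=C1C[C@@H](c2ccccc2)Oc2cc(O)c(I)c(O)c21
F2 | step 3 | (2S)-5,7-dihydroxy-8-[2-hydroxy-5-(2-hydroxybenzyl)benzyl]-6-iodo-2-phenylchroman-4-one | O=C1C[C@@H](c2ccccc2)Oc2c(Cc3cc(Cc4ccccc4O)ccc3O)c(O)c(I)c(O)c21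
F3 | step 3 | (2S)-5,7-dihydroxy-8-[2-hydroxy-5-(2-hydroxybenzyl)benzyl]-2-phenylchroman-4-one | O=C1C[C@@H](c2ccccc2)Oc2c(Cc3cc(Cc4ccccc4O)ccc3O)c(O)cc(O)c21
F4 | step 4 | 2-[(2-phenyl-4H-1,3,2-benzodioxaborin-6-yl)methyl]phenol | Oc1ccccc1Cc1ccc2OB(c3ccccc3)OCc2c1
F5 | step 1 | 2-hydroxy-5-(2-methoxybenzyl)benzaldehyde | COc1ccccc1Cc1ccc(O)c(C=O)c1
F6 | step 1 | 2-hydroxy-5-(2-hydroxybenzyl)benzaldehyde | O=Cc1cc(Cc2ccccc2O)ccc1O
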